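**Retrosynthetic overview**
1. The C6–O ester bond and the C14 aldehyde are made last; the C6 carbinol comes from a C6 ketone by reduction directed by the C4 hydroxyl.
2. The C8=C9 alkene comes from 1,4-hydrogenation of the C7=C8–C9=C10 diene of a dienone, itself unmasked from a C6 methyl enol ether; the C2 oxygen left by the ring-forming step is removed by reduction and radical deoxygenation.
3. Key disconnection C1–C5 and C1–C10: the methyl-bearing quaternary fusion carbon C1 is bonded to both C5 and C10, the two ends of the six-carbon run C5–C10 of the seven-membered ring. C1 is therefore taken as a carbenoid carbon inserted into the ipso–ortho bond of a benzene ring (C5–C10, OMe on C6, CH2O on C8) by an intramolecular Büchner reaction of an α-methyl α-diazoketone.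
4. The diazoketone comes from an aryl isopropyl ketone by enantioselective allylboration (C4), silylation, oxidative cleavage and acylation of diazoethane.
5. Ring order: the benzene ring is bought; the five-membered ring (C1–C5 bond) and the seven-membered ring (C1–C10 bond, C5–C10 cleavage) form together in the key step.

Key step: step 7

**Remarks on the chemistry**
- Numbering: C1 is the quaternary C–CH3 fusion carbon, C2 and C3 the ring CH2 groups, C4 the C(OH)(i-Pr) carbon, C5 the fusion CH, C6–C10 the other seven-ring carbons (C6 carries the ester oxygen, C8 carries C14). β is the face of the C1 methyl group. The target is 1R,4R,5S,6S in this numbering.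
- (4-Bromo-3-methoxyphenyl)methanol is taken as a catalogue compound; it is otherwise one i-Bu2AlH reduction away from methyl 4-bromo-3-methoxybenzoate.
- The enantiomer used for each chiral catalyst (steps 3 and 7) is the one that gives the stated configuration.
- The C2 carbinol made in step 8 is carried as whichever epimer forms, because C2 becomes CH2 in step 12.

**Route**

Step 1
Reactants: 1 (4-bromo-3-methoxyphenyl)methanol
Product: 2 tert-butyl[(4-bromo-3-methoxyphenyl)methoxy]diphenylsilane
Conditions: TBDPSCl, imidazole, DMF, rt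
Reagents that add atoms: tert-butyl(chloro)diphenylsilane, CC(C)(C)[Si](Cl)(c1ccccc1)c1ccccc1
Why: Imidazole-promoted O-silylation of the primary benzylic alcohol gives a TBDPS ether that withstands the organolithium, ozonolysis, weak-acid and HF·pyridine steps ahead.

Step 2
Reactants: 2 tert-butyl[(4-bromo-3-methoxyphenyl)methoxy]diphenylsilane; 3 N-methoxy-N-methylisobutyramide
Product: 6 1-[4-({[tert-butyl(diphenyl)silyl]oxy}methyl)-2-methoxyphenyl]-2-methylpropan-1-one, via aryllithium 4 (not isolated), via lithium hemiaminal alkoxide 5 (not isolated)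
Conditions: n-BuLi, THF, −78 °C; then 3, −78 → 0 °C; aqueous NH4Cl
Reagents that add atoms: none
Why: Bromine–lithium exchange outruns ortho-lithiation and the aryllithium adds once to the Weinreb amide, whose chelated tetrahedral adduct collapses to the ketone only on quench (Weinreb ketone synthesis).

Step 3
Reactants: 6 1-[4-({[tert-butyl(diphenyl)silyl]oxy}methyl)-2-methoxyphenyl]-2-methylpropan-1-one; 7 2-allyl-4,4,5,5-tetramethyl-1,3,2-dioxaborolane
Product: 8 (3R)-3-[4-({[tert-butyl(diphenyl)silyl]oxy}methyl)-2-methoxyphenyl]-2-methylhex-5-en-3-ol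
Conditions: 7 (1.5 equiv), 2-{[(3-tert-butyl-2-hydroxyphenyl)methyl]amino}-N,N,3-trimethylbutanamide (2.5 mol%; the enantiomer that delivers the R alcohol), NaOt-Bu (5 mol%), MeOH (2 equiv), toluene, 22 °C
Reagents that add atoms: none
Why: Aminophenol-catalysed enantioselective allylboration of a ketone, in which the catalyst-bound allylboron is delivered through a hydrogen-bonded six-membered transition state to one enantiotopic face of the carbonyl and so sets the tertiary carbinol carbon C4 as R under catalyst control.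

Step 4
Reactants: 8 (3R)-3-[4-({[tert-butyl(diphenyl)silyl]oxy}methyl)-2-methoxyphenyl]-2-methylhex-5-en-3-ol
Product: 9 triethylsilyl ether of 8 (C4 R)
Conditions: TESOTf, 2,6-lutidine, CH2Cl2, −20 °C → rt
Reagents that add atoms: triethylsilyl trifluoromethanesulfonate, CC[Si](CC)(CC)OS(=O)(=O)C(F)(F)F
Why: Silylation with a silyl triflate and a hindered pyridine base works on congested tertiary alcohols and masks the hydroxyl, which would otherwise capture the carbenoid by O–H insertion.

Step 5
Reactants: 9 triethylsilyl ether of 8 (C4 R)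
Product: 12 (3R)-3-[4-({[tert-butyl(diphenyl)silyl]oxy}methyl)-2-methoxyphenyl]-4-methyl-3-[(triethylsilyl)oxy]pentanoic acid, via 1,2,4-trioxolane 10 (not isolated), via aldehyde 11 (not isolated)
Conditions: O3, CH2Cl2, −78 °C; PPh3, −78 °C → rt; crude aldehyde: NaClO2, NaH2PO4, 2-methyl-2-butene, t-BuOH/H2O, 0 °C → rt
Reagents that add atoms: ozone, [O-][O+]=O; sodium chlorite, [Na+].[O-]Cl=O
Why: Ozonolysis of the only alkene (far more reactive than the anisole ring at −78 °C) followed by Pinnick oxidation shortens the allyl group to the CH2CO2H arm (C3 and C2) without touching the silyl ethers or C4.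

Step 6
Reactants: 12 (3R)-3-[4-({[tert-butyl(diphenyl)silyl]oxy}methyl)-2-methoxyphenyl]-4-methyl-3-[(triethylsilyl)oxy]pentanoic acid
Product: 14 (5R)-5-[4-({[tert-butyl(diphenyl)silyl]oxy}methyl)-2-methoxyphenyl]-2-diazo-6-methyl-5-[(triethylsilyl)oxy]heptan-3-one, via isobutyl carbonic mixed anhydride 13 (not isolated)
Conditions: i-BuOCOCl, Et3N, THF, −15 °C; then ethereal CH3CHN2 (from N-ethyl-N-nitrosourea/KOH, 3 equiv), −15 °C → rt
Reagents that add atoms: diazoethane, CC=[N+]=[N-]
Why: Acylation of diazoethane by a mixed carbonic anhydride (diazoketone synthesis of the Arndt–Eistert type) installs the carbenoid carbon C1 with its methyl group under conditions mild enough for the tertiary silyl ether.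

Step 7
Reactants: 14 (5R)-5-[4-({[tert-butyl(diphenyl)silyl]oxy}methyl)-2-methoxyphenyl]-2-diazo-6-methyl-5-[(triethylsilyl)oxy]heptan-3-one
Product: 16 (3R,8aR)-6-({[tert-butyl(diphenyl)silyl]oxy}methyl)-4-methoxy-8a-methyl-3-(propan-2-yl)-3-[(triethylsilyl)oxy]-3,8a-dihydroazulen-1(2H)-one, via norcaradiene 15 (not isolated)
Conditions: [Cu(MeCN)4]PF6 (5 mol%, monovalent copper), 2,2'-(propane-2,2-diyl)bis(4-phenyl-4,5-dihydro-1,3-oxazole) (6 mol%; the matched enantiomer), NaB[3,5-(CF3)2C6H3]4 (6 mol%), CH2Cl2, reflux, slow addition of 14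
Reagents that add atoms: none
Why: Loss of N2 gives an electrophilic copper carbenoid at C1 that adds to the ipso carbon C5 (activated by the ortho methoxy group) and the free ortho carbon C10; the C1–C5 bond closes the cyclopentanone in a 5-exo mode through the C2–C3–C4 tether and gives norcaradiene 15. Thermal disrotatory 6π electrocyclic opening then cleaves C5–C10, so the benzene ring becomes the seven-membered ring by ring expansion, C1 becomes the fusion carbon, and its methyl group blocks tautomerisation of the azulenone. The closest known reaction is the copper–bis(oxazoline)-catalysed intramolecular Büchner reaction of 2-diazo-5-arylpentan-3-ones. The new quaternary stereocentre C1 is set by the arene face that is attacked: allylic strain against the ortho methoxy group should keep the small silyloxy oxygen of C4 in the arene plane and turn the isopropyl group to the face away from the tether, so the methyl group ends cis to the C4 oxygen, and the matched ligand enantiomer reinforces this. The step needs C10 over the methoxy-bearing C6 (C6 is sterically shielded) and arene addition over insertion into the isopropyl C–H bond or attack on the silyl ether oxygen (copper carbenoids insert poorly into C–H bonds, and the tertiary triethylsilyl ether is hindered and weakly basic).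

Step 8
Reactants: 16 (3R,8aR)-6-({[tert-butyl(diphenyl)silyl]oxy}methyl)-4-methoxy-8a-methyl-3-(propan-2-yl)-3-[(triethylsilyl)oxy]-3,8a-dihydroazulen-1(2H)-one
Product: 17 C2 alcohol of 16 (1R,4R; C2 epimer not defined)
Conditions: NaBH4, MeOH/THF, −20 °C
Reagents that add atoms: none
Why: Borohydride 1,2-reduction of the isolated cyclopentanone at low temperature, where enolisation towards C3 and loss of the C4 silyloxy group are slow, turns C2 into a carbinol for later deoxygenation, so the configuration of the new C2 centre does not matter.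

Step 9
Reactants: 17 C2 alcohol of 16 (1R,4R; C2 epimer not defined)
Product: 18 trans-fused dienone (1R,4R,5R; H-5 α) with C2 hydroxyl; C4 triethylsilyl ether; C6 ketone; C7=C8 and C9=C10; C14 TBDPS ether
Conditions: AcOH/THF/H2O (3:1:1), rt
Reagents that add atoms: water, O
Why: General-acid-catalysed enol ether hydrolysis, in which rate-limiting protonation of C5 gives the C6 oxocarbenium ion and water then methanol loss give the ketone; the proton should enter on the convex α-face opposite the C1 methyl and C4 silyloxy groups, setting H-5 α (trans fusion), which should also be the more stable epimer because C6 then lies anti to isopropyl, while the weak-acid medium keeps the hydronium concentration low so that ionisation of the C4–O bond lags behind.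

Step 10
Reactants: 18 trans-fused dienone (1R,4R,5R)
Product: 19 β,γ-unsaturated ketone (1R,4R,5R) with C2 hydroxyl; C4 triethylsilyl ether; C6 ketone; C8=C9; C14 TBDPS ether
Conditions: (η6-naphthalene)Cr(CO)3 (15 mol%, zerovalent chromium), H2 (4 atm), THF, 40 °C
Reagents that add atoms: none
Why: Arene–Cr(CO)3-catalysed 1,4-hydrogenation of a cisoid 1,3-diene adds hydrogen only to the termini C7 and C10 through an η4-diene dihydride and leaves C8=C9, which is the net 1,6-reduction of the dienone with hydrogen on the α-carbon, and it forms no enolate that could conjugate the alkene or expel the C4 oxygen.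

Step 11
Reactants: 19 β,γ-unsaturated ketone (1R,4R,5R) with C2 hydroxyl
Product: 20 C2 O-phenyl thionocarbonate of 19
Conditions: PhOC(S)Cl, pyridine, DMAP (0.1 equiv), CH2Cl2, 0 °C → rt
Reagents that add atoms: O-phenyl chlorothionoformate, S=C(Cl)Oc1ccccc1
Why: DMAP-catalysed acylation of the only free hydroxyl gives the thionocarbonate needed for Barton–McCombie deoxygenation, and the weak pyridine base should leave the β,γ-enone where it is.

Step 12
Reactants: 20 C2 O-phenyl thionocarbonate of 19
Product: 21 β,γ-unsaturated ketone (1R,4R,5R) with C2 methylene; C4 triethylsilyl ether; C14 TBDPS ether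
Conditions: Bu3SnH, AIBN, toluene, 85 °C
Reagents that add atoms: none
Why: Barton–McCombie deoxygenation, in which the secondary C2 radical has no alkene placed for 3-exo or 5-exo closure now that C10 is sp3 and simply takes hydrogen from Bu3SnH.

Step 13
Reactants: 21 β,γ-unsaturated ketone (1R,4R,5R) with C4 triethylsilyl ether
Product: 22 β-hydroxy ketone (1R,4R,5R) with free C4 hydroxyl; C6 ketone; C8=C9; C14 TBDPS ether
Conditions: HF·pyridine, pyridine, THF, 0 °C → rt
Reagents that add atoms: none
Why: Buffered HF·pyridine desilylation cleaves the triethylsilyl ether while the primary TBDPS ether survives, and its non-basic medium avoids retro-aldol cleavage of the β-hydroxy ketone.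

Step 14
Reactants: 22 β-hydroxy ketone (1R,4R,5R)
Product: 23 diol (1R,4R,5S,6S) with 4β and 6α hydroxyls; C8=C9; C14 TBDPS ether
Conditions: Me4NBH(OAc)3, MeCN/AcOH (1:1), −30 → −10 °C
Reagents that add atoms: none
Why: Evans–Saksena hydroxyl-directed reduction, in which ligand exchange puts the borohydride on the β-oriented C4 oxygen and hydride is delivered intramolecularly to the β-face of the C6 carbonyl, giving the 1,3-anti diol with the C6 hydroxyl α (6S).

Step 15
Reactants: 24 4-hydroxybenzoic acid
Product: 26 4-[(tert-butyldimethylsilyl)oxy]benzoic acid, via bis-silyl derivative 25 (not isolated)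
Conditions: TBSCl (2.5 equiv), imidazole, DMF, rt; then AcOH/THF/H2O, rt
Reagents that add atoms: tert-butyl(chloro)dimethylsilane, CC(C)(C)[Si](C)(C)Cl
Why: Silylation covers both acidic groups and the labile silyl ester is then hydrolysed selectively by mild aqueous acid, leaving the aryl silyl ether.

Step 16
Reactants: 23 diol (1R,4R,5S,6S); 26 4-[(tert-butyldimethylsilyl)oxy]benzoic acid
Product: 27 C6 4-[(tert-butyldimethylsilyl)oxy]benzoate of 23 (1R,4R,5S,6S)
Conditions: DCC, DMAP, CH2Cl2, rt
Reagents that add atoms: none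
Why: Steglich esterification acylates the secondary C6 hydroxyl only, the tertiary C4 hydroxyl being unreactive, and touches no stereocentre.

Step 17
Reactants: 27 C6 4-[(tert-butyldimethylsilyl)oxy]benzoate of 23
Product: 28 (1R,4R,5S,6S)-4-hydroxy-14-hydroxydauc-8-en-6-yl 4-hydroxybenzoate (C14 allylic alcohol)
Conditions: Bu4NF, AcOH, THF, 0 °C → rt
Reagents that add atoms: none
Why: Fluoride desilylation removes the aryl TBS and primary TBDPS ethers in one operation, and the acetic acid buffer protects the benzoate ester from the basic fluoride.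

Step 18
Reactants: 28 C14 allylic alcohol
Product: 29 (3R,3aS,4S,8aR)-6-formyl-3-hydroxy-8a-methyl-3-(propan-2-yl)-1,2,3,3a,4,5,8,8a-octahydroazulen-4-yl 4-hydroxybenzoate
Conditions: activated MnO2 (excess), CH2Cl2, rt
Reagents that add atoms: none
Why: MnO2 allylic oxidation converts only the primary allylic alcohol into the enal, since the tertiary alcohol, the ester and the electron-poor phenol are inert to it.

**Compound list**
1 | (4-bromo-3-methoxyphenyl)methanol | OCc1ccc(Br)c(OC)c1 | starting material
2 | tert-butyl[(4-bromo-3-methoxyphenyl)methoxy]diphenylsilane | Brc1ccc(CO[Si](c2ccccc2)(c2ccccc2)C(C)(C)C)cc1OC | intermediate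
3 | N-methoxy-N-methylisobutyramide | CC(C)C(=O)N(C)OC | starting material
4 | [4-({[tert-butyl(diphenyl)silyl]oxy}methyl)-2-methoxyphenyl]lithium | [Li]c1ccc(CO[Si](c2ccccc2)(c2ccccc2)C(C)(C)C)cc1OC | intermediate
5 | lithium alkoxide of the N-methoxy-N-methyl hemiaminal from 4 and 3 | CC(C)C(O[Li])(N(C)OC)c1ccc(CO[Si](c2ccccc2)(c2ccccc2)C(C)(C)C)cc1OC | intermediate
6 | 1-[4-({[tert-butyl(diphenyl)silyl]oxy}methyl)-2-methoxyphenyl]-2-methylpropan-1-one | CC(C)C(=O)c1ccc(CO[Si](c2ccccc2)(c2ccccc2)C(C)(C)C)cc1OC | intermediate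
7 | 2-allyl-4,4,5,5-tetramethyl-1,3,2-dioxaborolane | C=CCB1OC(C)(C)C(C)(C)O1 | starting material
8 | (3R)-3-[4-({[tert-butyl(diphenyl)silyl]oxy}methyl)-2-methoxyphenyl]-2-methylhex-5-en-3-ol | CC(C)[C@](O)(CC=C)c1ccc(CO[Si](c2ccccc2)(c2ccccc2)C(C)(C)C)cc1OC | intermediate
9 | triethylsilyl ether of 8 (R) | CC(C)[C@](O[Si](CC)(CC)CC)(CC=C)c1ccc(CO[Si](c2ccccc2)(c2ccccc2)C(C)(C)C)cc1OC | intermediate
10 | 1,2,4-trioxolane (ozonide) of 9 | CC(C)[C@](O[Si](CC)(CC)CC)(CC1OCOO1)c1ccc(CO[Si](c2ccccc2)(c2ccccc2)C(C)(C)C)cc1OC | intermediate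
11 | (3R)-3-aryl-4-methyl-3-[(triethylsilyl)oxy]pentanal | CC(C)[C@](O[Si](CC)(CC)CC)(CC=O)c1ccc(CO[Si](c2ccccc2)(c2ccccc2)C(C)(C)C)cc1OC | intermediate
12 | (3R)-3-[4-({[tert-butyl(diphenyl)silyl]oxy}methyl)-2-methoxyphenyl]-4-methyl-3-[(triethylsilyl)oxy]pentanoic acid | CC(C)[C@](O[Si](CC)(CC)CC)(CC(=O)O)c1ccc(CO[Si](c2ccccc2)(c2ccccc2)C(C)(C)C)cc1OC | intermediate
13 | isobutyl carbonic mixed anhydride of 12 | CC(C)[C@](O[Si](CC)(CC)CC)(CC(=O)OC(=O)OCC(C)C)c1ccc(CO[Si](c2ccccc2)(c2ccccc2)C(C)(C)C)cc1OC | intermediate
14 | (5R)-5-[4-({[tert-butyl(diphenyl)silyl]oxy}methyl)-2-methoxyphenyl]-2-diazo-6-methyl-5-[(triethylsilyl)oxy]heptan-3-one | CC(C)[C@](O[Si](CC)(CC)CC)(CC(=O)C(C)=[N+]=[N-])c1ccc(CO[Si](c2ccccc2)(c2ccccc2)C(C)(C)C)cc1OC | intermediate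
15 | norcaradiene: cyclopropane C1–C5–C10 fused to the cyclopentanone and to the 6-methoxy-8-(silyloxymethyl)cyclohexadiene, C1 methyl cis to the C4 oxygen | CC(C)[C@]1(O[Si](CC)(CC)CC)CC(=O)[C@]2(C)[C@H]3C=C(CO[Si](c4ccccc4)(c4ccccc4)C(C)(C)C)C=C(OC)[C@@]123 | intermediate
16 | (3R,8aR)-6-({[tert-butyl(diphenyl)silyl]oxy}methyl)-4-methoxy-8a-methyl-3-(propan-2-yl)-3-[(triethylsilyl)oxy]-3,8a-dihydroazulen-1(2H)-one | CC(C)[C@]1(O[Si](CC)(CC)CC)CC(=O)[C@]2(C)C=CC(CO[Si](c3ccccc3)(c3ccccc3)C(C)(C)C)=CC(OC)=C21 | intermediate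
17 | C2 alcohol of 16 (1R,4R; C2 epimer not defined) | CC(C)[C@]1(O[Si](CC)(CC)CC)CC(O)[C@]2(C)C=CC(CO[Si](c3ccccc3)(c3ccccc3)C(C)(C)C)=CC(OC)=C21 | intermediate
18 | trans-fused dienone (1R,4R,5R): C2 hydroxyl, C4 triethylsilyl ether, C6 ketone, C7=C8 and C9=C10, C14 TBDPS ether | CC(C)[C@]1(O[Si](CC)(CC)CC)CC(O)[C@]2(C)C=CC(CO[Si](c3ccccc3)(c3ccccc3)C(C)(C)C)=CC(=O)[C@H]21 | intermediate
19 | β,γ-unsaturated ketone (1R,4R,5R): C2 hydroxyl, C4 triethylsilyl ether, C6 ketone, C8=C9, C14 TBDPS ether | CC(C)[C@]1(O[Si](CC)(CC)CC)CC(O)[C@]2(C)CC=C(CO[Si](c3ccccc3)(c3ccccc3)C(C)(C)C)CC(=O)[C@H]21 | intermediate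
20 | C2 O-phenyl thionocarbonate of 19 | CC(C)[C@]1(O[Si](CC)(CC)CC)CC(OC(=S)Oc3ccccc3)[C@]2(C)CC=C(CO[Si](c3ccccc3)(c3ccccc3)C(C)(C)C)CC(=O)[C@H]21 | intermediate
21 | β,γ-unsaturated ketone (1R,4R,5R): C2 methylene, C4 triethylsilyl ether, C14 TBDPS ether | CC(C)[C@]1(O[Si](CC)(CC)CC)CC[C@]2(C)CC=C(CO[Si](c3ccccc3)(c3ccccc3)C(C)(C)C)CC(=O)[C@H]21 | intermediate
22 | β-hydroxy ketone (1R,4R,5R): 4β-hydroxyl, C6 ketone, C8=C9, C14 TBDPS ether | CC(C)[C@]1(O)CC[C@]2(C)CC=C(CO[Si](c3ccccc3)(c3ccccc3)C(C)(C)C)CC(=O)[C@H]21 | intermediate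
23 | diol (1R,4R,5S,6S): 4β- and 6α-hydroxyls, C8=C9, C14 TBDPS ether | CC(C)[C@]1(O)CC[C@]2(C)CC=C(CO[Si](c3ccccc3)(c3ccccc3)C(C)(C)C)C[C@H](O)[C@H]21 | intermediate
24 | 4-hydroxybenzoic acid | O=C(O)c1ccc(O)cc1 | starting material
25 | tert-butyldimethylsilyl 4-[(tert-butyldimethylsilyl)oxy]benzoate | CC(C)(C)[Si](C)(C)OC(=O)c1ccc(O[Si](C)(C)C(C)(C)C)cc1 | intermediate
26 | 4-[(tert-butyldimethylsilyl)oxy]benzoic acid | O=C(O)c1ccc(O[Si](C)(C)C(C)(C)C)cc1 | intermediate
27 | C6 4-[(tert-butyldimethylsilyl)oxy]benzoate of 23 (1R,4R,5S,6S) | CC(C)[C@]1(O)CC[C@]2(C)CC=C(CO[Si](c3ccccc3)(c3ccccc3)C(C)(C)C)C[C@H](OC(=O)c3ccc(O[Si](C)(C)C(C)(C)C)cc3)[C@H]21 | intermediate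
28 | (3R,3aS,4S,8aR)-3-hydroxy-6-(hydroxymethyl)-8a-methyl-3-(propan-2-yl)-1,2,3,3a,4,5,8,8a-octahydroazulen-4-yl 4-hydroxybenzoate | CC(C)[C@]1(O)CC[C@]2(C)CC=C(CO)C[C@H](OC(=O)c3ccc(O)cc3)[C@H]21 | intermediate
29 | (3R,3aS,4S,8aR)-6-formyl-3-hydroxy-8a-methyl-3-(propan-2-yl)-1,2,3,3a,4,5,8,8a-octahydroazulen-4-yl 4-hydroxybenzoate | CC(C)[C@]1(O)CC[C@]2(C)CC=C(C=O)C[C@H](OC(=O)c3ccc(O)cc3)[C@H]21 | target

**Step count**
Total: 18 steps. Longest linear sequence: 17 steps (steps 1–14 and 16–18); step 15 is a one-step side branch.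

**Steps most likely to fail, with fallbacks**

Step 7 (key step). The carbenoid may be consumed by insertion into the isopropyl C–H bond, by attack on the silyl ether oxygen or by 1,2-hydride shift to an enone, or it may add to the arene with poor facial selectivity and give the C1 epimer. The fallback runs the ring expansion with the unsubstituted carbenoid and completes C1 afterwards, so that facial control in the carbenoid step no longer matters. It sets out from acid 12: the mixed anhydride 13 is treated with CH2N2 to give the terminal diazoketone (4R)-4-aryl-1-diazo-5-methyl-4-[(triethylsilyl)oxy]hexan-2-one F1. Rh2(OAc)4 (divalent rhodium) in CH2Cl2 then effects the parent Büchner cyclisation to the C1–H azulenone F2. LiN(SiMe3)2 in THF at −78 °C should remove the C1 hydrogen, whose enolate is conjugated with the triene, in preference to the C3 hydrogens, whose enolate could expel the C4 silyloxy group. MeI should then alkylate C1 on the face away from the isopropyl group, returning to 16.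

Step 9. Acid may ionise the C4–O bond through the vinylogous ketal (loss or scrambling of the C4 oxygen), the free C2 hydroxyl may add to C6 or C8, or C5 may be protonated from the wrong face. The fallback changes the order of events. It sets out from 16: the same AcOH/THF/H2O hydrolysis is run while C2 is still a carbonyl, which inductively retards ionisation at C4 and leaves no free hydroxyl, giving the trans-fused diketone F3. NaBH4 in MeOH/CH2Cl2 at −78 °C should then reduce the saturated cyclopentanone in preference to the doubly conjugated C6 carbonyl, returning to 18.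

Step 10. The chromium catalyst may fail to bind the hindered trisubstituted diene and leave 18 unchanged, or prolonged heating may move the new alkene into conjugation with the ketone. The fallback replaces hydrogenation by polar conjugate reduction. It sets out from 18: [(Ph3P)CuH]6 in THF containing water should deliver hydride to the δ-carbon C10 (the β-carbon C8 is fully substituted), and the copper dienolate is protonated kinetically at C7, returning directly to 19. This fallback adds no compound (none F0).

**Further compounds**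
F1 | step 7 | (4R)-4-[4-({[tert-butyl(diphenyl)silyl]oxy}methyl)-2-methoxyphenyl]-1-diazo-5-methyl-4-[(triethylsilyl)oxy]hexan-2-one | CC(C)[C@](O[Si](CC)(CC)CC)(CC(=O)C=[N+]=[N-])c1ccc(CO[Si](c2ccccc2)(c2ccccc2)C(C)(C)C)cc1OC
F2 | step 7 | (3R)-6-({[tert-butyl(diphenyl)silyl]oxy}methyl)-4-methoxy-3-(propan-2-yl)-3-[(triethylsilyl)oxy]-3,8a-dihydroazulen-1(2H)-one (C1–H, C1 not defined) | CC(C)[C@]1(O[Si](CC)(CC)CC)CC(=O)C2C=CC(CO[Si](c3ccccc3)(c3ccccc3)C(C)(C)C)=CC(OC)=C21
F3 | step 9 | trans-fused diketone (1R,4R,5R): C2 ketone, C4 triethylsilyl ether, C6 ketone, C7=C8 and C9=C10, C14 TBDPS ether | CC(C)[C@]1(O[Si](CC)(CC)CC)CC(=O)[C@]2(C)C=CC(CO[Si](c3ccccc3)(c3ccccc3)C(C)(C)C)=CC(=O)[C@H]21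
F0 | step 10 | none | none
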